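**Plan**
- Cuts: first C8–CHO; then, after putting a C3=C4 double bond back, C4–C4a and O1–C2 of the pyran ring, which separates an acylphloroglucinol from a C11 enal. The enal is cut at its C=C bond to (+)-nopinone, the aryl ketone at its acyl–aryl bond to phloroglucinol.
- Enabling feature (chroman numbering O1–C8a; pinane atoms primed, C6' = CMe2 bridge, C7' = CH2 bridge): the spiro atom C2 = C2' bears O1 on the C7' face and is flanked by C3–C4. The ring O1–C2–C3–C4–C4a–C8a is therefore the retron of a 2H-chromene, that is of the vinyl ortho-quinone methide O=C8a–C4a=C4–C3=C2.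
- Forward: the arene and the pinane bicycle are bought. Nopinone is homologated to the enal (steps 1–2), phloroglucinol is acylated and its oxygens differentiated (steps 3–6), and the pyran ring, the only ring made, closes in step 7. Hydrogenation with debenzylation (step 8) and formylation at C8 (step 9) finish the route.
- One ortho oxygen is carried as a benzyl ether, so that the single remaining ortho hydroxyl stays chelated to the ketone and the ring closes on the para oxygen. The benzyl group leaves during the hydrogenation.
- Stereochemistry: C1' and C5' come unchanged from (+)-nopinone; C2 is set in step 7 by bonding of oxygen to the C7' face of C2', away from the gem-dimethyl bridge.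

Key step: step 7

Assumption: (1R,5S)-(+)-nopinone, the ozonolysis product of (−)-β-pinene, is a commercial compound and is used as bought; "pinane" means 6,6-dimethylbicyclo[3.1.1]heptane.

**Step 1**
Reactants: 1 (1R,5S)-(+)-nopinone; 2 diethyl (cyanomethyl)phosphonate
Product: 3 (2E)-2-[(1R,5S)-6,6-dimethylbicyclo[3.1.1]heptan-2-ylidene]acetonitrile
Conditions: NaH, THF, 0 °C → reflux
Reagents that add atoms: none
Why: Horner–Wadsworth–Emmons olefination with the small cyanomethylphosphonate anion should convert the hindered ketone, whose bridgehead centres cannot epimerize, into the conjugated nitrile with the cyano group anti to the bridgehead C1' (E), a geometry that is not carried into the target.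

**Step 2**
Reactants: 3 (2E)-2-[(1R,5S)-6,6-dimethylbicyclo[3.1.1]heptan-2-ylidene]acetonitrile
Product: 5 (2E)-2-[(1R,5S)-6,6-dimethylbicyclo[3.1.1]heptan-2-ylidene]acetaldehyde, via N-aluminio aldimine 4 (not isolated)
Conditions: iBu2AlH (1.2 equiv), PhMe, −78 °C; then H2O, aq. KNaC4H4O6, 0 °C → rt
Reagents that add atoms: water, O
Why: Partial reduction of a conjugated nitrile with iBu2AlH should stop at the aluminium aldimine, which is stable at −78 °C and is hydrolysed to the enal on near-neutral aqueous work-up, the alkene and the cyclobutane being inert to the hydride.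

**Step 3**
Reactants: 6 phloroglucinol; 7 isovaleryl chloride
Product: 8 3-methyl-1-(2,4,6-trihydroxyphenyl)butan-1-one (isovalerylphloroglucinol)
Conditions: AlCl3 (3 equiv), PhNO2/CH2Cl2, 0 → 40 °C; then aq. HCl
Reagents that add atoms: none
Why: Friedel–Crafts C-acylation of phloroglucinol should stop after one acyl group, because the ketone complexed to AlCl3 deactivates the ring, as is standard for acylphloroglucinols.

**Step 4**
Reactants: 8 isovalerylphloroglucinol
Product: 9 1-[2-hydroxy-4,6-bis(methoxymethoxy)phenyl]-3-methylbutan-1-one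
Conditions: MOMCl (2.2 equiv), iPr2NEt, CH2Cl2, 0 °C → rt
Reagents that add atoms: chloromethyl methyl ether, COCCl
Why: O-Alkylation (Williamson-type acetal formation) should take the para hydroxyl and one ortho hydroxyl and spare the second ortho hydroxyl, which is hydrogen-bonded to the ketone, the usual behaviour of 2,4,6-trihydroxyaryl ketones.

**Step 5**
Reactants: 9 1-[2-hydroxy-4,6-bis(methoxymethoxy)phenyl]-3-methylbutan-1-one
Product: 10 1-[2-(benzyloxy)-4,6-bis(methoxymethoxy)phenyl]-3-methylbutan-1-one
Conditions: BnBr, K2CO3, DMF, 60 °C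
Reagents that add atoms: benzyl bromide, BrCc1ccccc1
Why: Williamson etherification of the remaining chelated phenol should proceed under warm carbonate/DMF conditions, to which the MOM acetals and the ketone are stable.

**Step 6**
Reactants: 10 1-[2-(benzyloxy)-4,6-bis(methoxymethoxy)phenyl]-3-methylbutan-1-one
Product: 11 1-[2-(benzyloxy)-4,6-dihydroxyphenyl]-3-methylbutan-1-one
Conditions: HCl (1.25 M in MeOH), rt → 40 °C
Reagents that add atoms: none
Why: Acid-catalysed transacetalization in methanol should remove both MOM groups while the aryl benzyl ether and the ketone survive, freeing the para hydroxyl that becomes O1 and leaving one chelated ortho hydroxyl.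

**Step 7**
Reactants: 11 1-[2-(benzyloxy)-4,6-dihydroxyphenyl]-3-methylbutan-1-one; 5 (2E)-2-[(1R,5S)-6,6-dimethylbicyclo[3.1.1]heptan-2-ylidene]acetaldehyde
Product: 13 (2R,1'R,5'S)-7-(benzyloxy)-5-hydroxy-6-(3-methylbutanoyl)spiro[2H-chromene-2,2'-pinane], via vinyl ortho-quinone methide 12 (not isolated)
Conditions: 5 (1.5 equiv), ethylenediammonium diacetate (20 mol %), PhMe, 110 °C
Reagents that add atoms: none
Why: The diammonium salt turns enal 5 into an iminium ion, the ring carbon of 11 that lies between the two free hydroxyls adds to it (C4–C4a), and loss of the amine leaves vinyl ortho-quinone methide 12, which closes by a thermal disrotatory oxa-6π electrocyclization (O1–C2). The closest known reaction type is the amine-salt-mediated Knoevenagel condensation/oxa-6π electrocyclization of resorcinols and acylphloroglucinols with β,β-disubstituted enals such as citral. The pyran ring thus closes in the pericyclic 6π mode with C2' neutral throughout, so that neither a Wagner–Meerwein shift nor opening of the cyclobutane can intervene. The spiro centre C2 is set by the bicycle: oxygen should bond to the face of C2' that carries the CH2 bridge C7', because the gem-dimethyl bridge C6' screens the other face, and this gives the (2R) centre of the target whatever the geometry of the enal. The regioselectivity needed is closure on the hydroxyl para to the ketone, and it is secured by the benzyl ether, which leaves a single ortho hydroxyl locked in a hydrogen bond to the carbonyl group, as in 2,4-dihydroxyaryl ketones that close on the 4-hydroxyl. Should some C–C bonding occur at the other free ring carbon, the ring would close on the same oxygen and the regioisomeric benzyl ether would merge with 13 at diol 14 in step 8.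

**Step 8**
Reactants: 13 (2R,1'R,5'S)-7-(benzyloxy)-5-hydroxy-6-(3-methylbutanoyl)spiro[2H-chromene-2,2'-pinane]
Product: 14 (2R,1'R,5'S)-5,7-dihydroxy-6-(3-methylbutanoyl)spiro[chromane-2,2'-pinane]
Conditions: H2 (1 atm), 10% Pd/C, EtOAc, rt
Reagents that add atoms: none
Why: Heterogeneous catalytic hydrogenation should saturate the cis-disubstituted styrenic C3=C4 bond and hydrogenolyse the benzyl ether in one operation, the chelated aryl ketone and the cyclobutane not being reduced under these mild conditions and no bond to C2 being broken.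

**Step 9**
Reactants: 14 (2R,1'R,5'S)-5,7-dihydroxy-6-(3-methylbutanoyl)spiro[chromane-2,2'-pinane]
Product: 16 euglobal G3, via aryl iminium chloride 15 (not isolated)
Conditions: POCl3 (1.5 equiv), DMF (3 equiv), EtOAc, 0 °C → rt; then H2O, 0 °C → rt
Reagents that add atoms: N,N-dimethylformamide, CN(C)C=O; water, O
Why: Vilsmeier–Haack formylation should attack C8, the only unsubstituted ring carbon, ortho to the C7 hydroxyl and para to the C5 hydroxyl, as in the formylation of acylphloroglucinols, without a strong Lewis acid that could ionize the tertiary C2–O1 bond, and cold water hydrolyses the iminium salt to the aldehyde.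

**Compound list**
1 | (1R,5S)-6,6-dimethylbicyclo[3.1.1]heptan-2-one, (+)-nopinone | O=C1CC[C@H]2C[C@@H]1C2(C)C | starting material
2 | diethyl (cyanomethyl)phosphonate | CCOP(=O)(CC#N)OCC | starting material
3 | (2E)-2-[(1R,5S)-6,6-dimethylbicyclo[3.1.1]heptan-2-ylidene]acetonitrile | N#C/C=C1\CC[C@H]2C[C@@H]1C2(C)C | intermediate
4 | (1E,2E)-N-(diisobutylalumanyl)-2-[(1R,5S)-6,6-dimethylbicyclo[3.1.1]heptan-2-ylidene]ethan-1-imine (formed in the flask, not isolated) | CC(C)C[Al](CC(C)C)/N=C/C=C1\CC[C@H]2C[C@@H]1C2(C)C | intermediate
5 | (2E)-2-[(1R,5S)-6,6-dimethylbicyclo[3.1.1]heptan-2-ylidene]acetaldehyde | O=C/C=C1\CC[C@H]2C[C@@H]1C2(C)C | intermediate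
6 | phloroglucinol (benzene-1,3,5-triol) | Oc1cc(O)cc(O)c1 | starting material
7 | isovaleryl chloride (3-methylbutanoyl chloride) | CC(C)CC(Cl)=O | starting material
8 | 3-methyl-1-(2,4,6-trihydroxyphenyl)butan-1-one | CC(C)CC(=O)c1c(O)cc(O)cc1O | intermediate
9 | 1-[2-hydroxy-4,6-bis(methoxymethoxy)phenyl]-3-methylbutan-1-one | CC(C)CC(=O)c1c(O)cc(OCOC)cc1OCOC | intermediate
10 | 1-[2-(benzyloxy)-4,6-bis(methoxymethoxy)phenyl]-3-methylbutan-1-one | CC(C)CC(=O)c1c(OCc2ccccc2)cc(OCOC)cc1OCOC | intermediate
11 | 1-[2-(benzyloxy)-4,6-dihydroxyphenyl]-3-methylbutan-1-one | CC(C)CC(=O)c1c(O)cc(O)cc1OCc1ccccc1 | intermediate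
12 | (6Z)-3-(benzyloxy)-5-hydroxy-4-(3-methylbutanoyl)-6-{(2E)-2-[(1R,5S)-6,6-dimethylbicyclo[3.1.1]heptan-2-ylidene]ethylidene}cyclohexa-2,4-dien-1-one (vinyl ortho-quinone methide, formed in the flask, not isolated) | O=C1C=C(OCc2ccccc2)C(C(=O)CC(C)C)=C(O)/C1=C/C=C3\CC[C@H]4C[C@@H]3C4(C)C | intermediate
13 | (2R,1'R,5'S)-7-(benzyloxy)-5-hydroxy-6-(3-methylbutanoyl)spiro[2H-chromene-2,2'-pinane]; O1 on the face of the C7' methylene bridge | CC(C)CC(=O)c1c(OCc2ccccc2)cc3c(c1O)C=C[C@@]4(CC[C@H]5C[C@@H]4C5(C)C)O3 | intermediate
14 | (2R,1'R,5'S)-5,7-dihydroxy-6-(3-methylbutanoyl)spiro[chromane-2,2'-pinane] | CC(C)CC(=O)c1c(O)cc2c(c1O)CC[C@@]1(CC[C@H]3C[C@@H]1C3(C)C)O2 | intermediate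
15 | N-{[(2R,1'R,5'S)-5,7-dihydroxy-6-(3-methylbutanoyl)spiro[chromane-2,2'-pinan]-8-yl]methylidene}-N-methylmethanaminium chloride (formed in the flask, not isolated) | CC(C)CC(=O)c1c(O)c(C=[N+](C)C)c2c(c1O)CC[C@@]1(CC[C@H]3C[C@@H]1C3(C)C)O2.[Cl-] | intermediate
16 | euglobal G3, (2R,1'R,5'S)-5,7-dihydroxy-6-(3-methylbutanoyl)spiro[chromane-2,2'-pinane]-8-carbaldehyde | CC(C)CC(=O)c1c(O)c(C=O)c2c(c1O)CC[C@@]1(CC[C@H]3C[C@@H]1C3(C)C)O2 | target

**Count and risks**
Total: 9 steps. Longest linear sequence: 7 steps (phloroglucinol 6 to 16, steps 3–9); the terpene branch is 2 steps to enal 5.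

Step 7. The condensation may be slow with a hindered enal that can deconjugate or self-condense through its dienamine, and the ring closure may discriminate the two faces of C2' incompletely. The fallback sets out from 11 and builds the pyran ring by a three-component Knoevenagel/hetero-Diels–Alder sequence. Paraformaldehyde, NaOAc and AcOH at 80 °C should convert 11 into the ortho-quinone methide 3-(benzyloxy)-5-hydroxy-6-methylidene-4-(3-methylbutanoyl)cyclohexa-2,4-dien-1-one F1. This is trapped in the flask by excess (−)-β-pinene (C=C1CC[C@H]2C[C@@H]1C2(C)C) in an inverse-demand [4+2] cycloaddition, the alkene being attacked on its C7' face and oxygen bonding to the more substituted carbon. The cycloadduct is the saturated benzyl ether (2R,1'R,5'S)-7-(benzyloxy)-5-hydroxy-6-(3-methylbutanoyl)spiro[chromane-2,2'-pinane] F2, and hydrogenolysis (H2, Pd/C, EtOAc) returns to the route at 14.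

Step 9. The acid set free may ionize the tertiary C2–O1 bond and start a skeletal rearrangement of the pinane, or the chloroiminium reagent may attack the α-methylene of the ortho-hydroxyaryl ketone and cyclize to a chromone. The fallback sets out from 14 and introduces the carbon at the alcohol oxidation level under basic conditions. MgCl2, Et3N and paraformaldehyde in MeCN at reflux (magnesium phenoxide-directed ortho-hydroxymethylation) should give the salicyl alcohol (2R,1'R,5'S)-5,7-dihydroxy-8-(hydroxymethyl)-6-(3-methylbutanoyl)spiro[chromane-2,2'-pinane] F3. This is oxidized in the same flask by hydride transfer to a second molecule of formaldehyde, arriving at 16.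

Step 2. The aluminium aldimine may be over-reduced, or the exocyclic double bond may migrate while the imine is hydrolysed. The fallback sets out from 1 and passes through the ester oxidation level. Horner–Wadsworth–Emmons reaction with triethyl phosphonoacetate (NaH, THF) gives ethyl (2E)-2-[(1R,5S)-6,6-dimethylbicyclo[3.1.1]heptan-2-ylidene]acetate F4. Full reduction with iBu2AlH (CH2Cl2, −78 °C) gives (2E)-2-[(1R,5S)-6,6-dimethylbicyclo[3.1.1]heptan-2-ylidene]ethanol F5, and MnO2 in CH2Cl2 oxidizes this allylic alcohol to 5, where the route is rejoined.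

**Further compounds**
F1 | step 7 | 3-(benzyloxy)-5-hydroxy-6-methylidene-4-(3-methylbutanoyl)cyclohexa-2,4-dien-1-one | O=C1C=C(OCc2ccccc2)C(C(=O)CC(C)C)=C(O)C1=C
F2 | step 7 | (2R,1'R,5'S)-7-(benzyloxy)-5-hydroxy-6-(3-methylbutanoyl)spiro[chromane-2,2'-pinane] | CC(C)CC(=O)c1c(OCc2ccccc2)cc3c(c1O)CC[C@@]4(CC[C@H]5C[C@@H]4C5(C)C)O3
F3 | step 9 | (2R,1'R,5'S)-5,7-dihydroxy-8-(hydroxymethyl)-6-(3-methylbutanoyl)spiro[chromane-2,2'-pinane] | CC(C)CC(=O)c1c(O)c(CO)c2c(c1O)CC[C@@]1(CC[C@H]3C[C@@H]1C3(C)C)O2
F4 | step 2 | ethyl (2E)-2-[(1R,5S)-6,6-dimethylbicyclo[3.1.1]heptan-2-ylidene]acetate | CCOC(=O)/C=C1\CC[C@H]2C[C@@H]1C2(C)C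
F5 | step 2 | (2E)-2-[(1R,5S)-6,6-dimethylbicyclo[3.1.1]heptan-2-ylidene]ethanol | OC/C=C1\CC[C@H]2C[C@@H]1C2(C)C
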